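**Assumptions:** Isopoegin B (5,2',4'-trihydroxy-7-methoxy-5'-prenylisoflavone) has no stereocentres, so there is no enantiomer to control. The one transient stereocentre in compound 6 is racemic and is destroyed in Step 5. I assume 2',6'-dihydroxy-4'-methoxyacetophenone is purchasable.

## Retrosynthetic overview
1. The C5'–prenyl bond is made last, by Pd-catalysed Stille coupling of a 5'-bromo isoflavone. An electron-rich prenyl alkene would not survive the oxidative key step, so it cannot be carried through earlier.
2. The isoflavone is made by a biomimetic oxidative 1,2-aryl shift of a 2'-hydroxychalcone (hypervalent iodine in MeOH/orthoformate), then acid-mediated ring closure. This replaces the usual 3-iodochromone Suzuki or deoxybenzoin routes.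
3. The chalcone comes from Claisen–Schmidt condensation of commercial 2',6'-dihydroxy-4'-methoxyacetophenone with a bis-MOM-protected 5-bromo-2,4-dihydroxybenzaldehyde.
4. Only the γ-pyrone ring is formed during the synthesis, and it closes in Step 5, after the aryl shift. Both benzene rings come from commercial materials.

## Route

**Step 1**
Reactants: 1 (2,4-dihydroxybenzaldehyde)
Product: 2 (5-bromo-2,4-dihydroxybenzaldehyde)
Conditions: NBS (1.0 equiv), MeCN, 0 °C → rt
Reagents that add atoms: N-bromosuccinimide, O=C1CCC(=O)N1Br (supplies Br)
Why: Electrophilic aromatic bromination goes to C5, which is para to the 2-OH, ortho to the 4-OH and the least hindered activated site.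

**Step 2**
Reactants: 2
Product: 3 (5-bromo-2,4-bis(methoxymethoxy)benzaldehyde)
Conditions: MOMCl (2.5 equiv), i-Pr2NEt (3 equiv), CH2Cl2, 0 °C → rt
Reagents that add atoms: chloromethyl methyl ether, COCCl (supplies the MOM groups)
Why: Both phenols are masked as acid-labile MOM ethers so they survive the base of Step 3 and the oxidant of Step 4. Both MOM groups are removed in Step 5.

**Step 3**
Reactants: 3; 4 (2',6'-dihydroxy-4'-methoxyacetophenone)
Product: 5 ((E)-1-(2,6-dihydroxy-4-methoxyphenyl)-3-[5-bromo-2,4-bis(MOMO)phenyl]prop-2-en-1-one)
Conditions: 50% aq. KOH, EtOH, rt, 48 h; quench with sat. NH4Cl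
Reagents that add atoms: none
Why: Claisen–Schmidt aldol condensation gives the thermodynamically favoured E-enone. The two equivalent phenols only consume extra base.

**Step 4**
Reactants: 5
Product: 6 (racemic 1-(2,6-dihydroxy-4-methoxyphenyl)-2-[5-bromo-2,4-bis(MOMO)phenyl]-3,3-dimethoxypropan-1-one)
Conditions: PhI(OH)OTs (HTIB, 1.3 equiv), CH(OMe)3/MeOH (3:1), 0 °C → rt, 2 h
Reagents that add atoms: trimethyl orthoformate, COC(OC)OC, and methanol, CO (together they supply the two acetal OMe groups; the iodine reagent is not incorporated)
Why: This is the oxidative 2,3-aryl migration of 2'-hydroxychalcones, a biomimetic isoflavone-synthase-type rearrangement. I(III) activates the enone, MeOH adds at the β-carbon, and the electron-rich 2,4-dioxygenated aryl group shifts through a phenonium ion with loss of PhI, giving the β-ketoacetal. The one new stereocentre is racemic and is lost in Step 5. The aryl bromide is retained because the alkene is not yet prenylated.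

**Step 5**
Reactants: 6
Product: 7 (3-(5-bromo-2,4-dihydroxyphenyl)-5-hydroxy-7-methoxy-4H-chromen-4-one)
Conditions: conc. HCl (cat.–2 M), MeOH, reflux, 1–2 h
Reagents that add atoms: none
Why: Acid cleaves both MOM ethers and the acetal. The free 2'-OH of the A ring then closes onto the oxocarbenium and loses MeOH, forming the γ-pyrone and the C2=C3 double bond. This planarises C3, so no stereochemistry remains. The 5-OH stays free because it is chelated to the carbonyl.

**Step 6**
Reactants: 7; 8 (prenyltributylstannane)
Product: 9 (Isopoegin B)
Conditions: Pd(PPh3)4 (10 mol%), 8 (3 equiv), LiCl, DMF, 90 °C, 12 h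
Reagents that add atoms: none other than 8, which is a numbered reactant
Why: Stille cross-coupling of the aryl bromide with the allylstannane should give the linear (α) prenylarene, because reductive elimination occurs from the η1/η3-prenyl-Pd at the less hindered primary carbon. Excess stannane compensates for partial protonolysis by the free phenols. Nothing else in the molecule is altered.

## Compound list
| No. | Name | SMILES | Role |
|---|---|---|---|
| 1 | 2,4-Dihydroxybenzaldehyde | O=Cc1ccc(O)cc1O | starting material |
| 2 | 5-Bromo-2,4-dihydroxybenzaldehyde | O=Cc1cc(Br)c(O)cc1O | intermediate |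
| 3 | 5-Bromo-2,4-bis(methoxymethoxy)benzaldehyde | O=Cc1cc(Br)c(OCOC)cc1OCOC | intermediate |
| 4 | 2',6'-Dihydroxy-4'-methoxyacetophenone | CC(=O)c1c(O)cc(OC)cc1O | starting material |
| 5 | (E)-Chalcone, 5-bromo-2,4-bis(MOMO)-B ring | COc1cc(O)c(C(=O)/C=C/c2cc(Br)c(OCOC)cc2OCOC)c(O)c1 | intermediate |
| 6 | β-Ketoacetal (racemic) | COc1cc(O)c(C(=O)C(c2cc(Br)c(OCOC)cc2OCOC)C(OC)OC)c(O)c1 | intermediate |
| 7 | 5'-Bromo-5,2',4'-trihydroxy-7-methoxyisoflavone | COc1cc(O)c2c(=O)c(-c3cc(Br)c(O)cc3O)coc2c1 | intermediate |
| 8 | Prenyltributylstannane | CCCC[Sn](CCCC)(CCCC)CC=C(C)C | starting material |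
| 9 | Isopoegin B (achiral) | COc1cc(O)c2c(=O)c(-c3cc(CC=C(C)C)c(O)cc3O)coc2c1 | target |

## Totals
Total steps: 6. Longest linear sequence: 6 (1 → 2 → 3 → 5 → 6 → 7 → 9).

## Three steps most likely to fail
1. **Step 4, oxidative rearrangement.** Free phenols and electron-rich rings may be over-oxidised, and MOM groups may be cleaved by the TsOH released. Fallback: change the route to the 3-iodochromone approach. Build 3-iodo-5-hydroxy-7-methoxychromone from 4 (DMF-DMA, then I2), then Suzuki-couple it with 2,4-bis(MOMO)-5-prenylphenylboronic acid and remove the MOM groups.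
2. **Step 6, Stille prenylation.** The ortho-hydroxy aryl bromide may be slow to react, and α/γ (prenyl versus reverse-prenyl) selectivity is uncertain. Fallback: Stille-couple 7 with allyltributyltin, then convert the allyl group to prenyl by cross-metathesis with 2-methyl-2-butene using a Hoveyda–Grubbs II catalyst.
3. **Step 3, Claisen–Schmidt condensation.** The acetophenone dianion is poorly nucleophilic and the aldehyde is electron-rich, so conversion may be low. Fallback: protect 4 as its 2',6'-bis-MOM ether, form the lithium enolate with LiHMDS, and run an aldol with 3 followed by dehydration (Ms2O, Et3N). The acid in Step 5 still removes all MOM groups.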